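The target you want also sits on the catalyst that makes it, and the pace of this flask goes with the catalyst that the growing target leaves free.

    catalyst + target ⇌ idle complex, settled at all times (K1 = 820 /M)
    target ⇌ isomer of the product (K2 = 0.89, k2 = 0.057 /s)
    gas phase ⇌ dissolved gas, rate k3*(csat - [dissolved gas]) (k3 = 5.9 /s, csat = 7.8 mM)
    starting material + dissolved gas + catalyst → catalyst + target (k4 = 2500 /M²/s)

starting material 20 mM; gas phase 7.8 mM (held); catalyst 5 mol%; time 1.5 min

1. how much target and idle complex together there is at 1.5 min, in percent of the starting material charged
2. concentration of dissolved gas in solution at 50 s, in percent of saturation
3. the change that raises the amount of target and idle complex together at 1.5 min, in percent of the starting material charged most ("none" if none brings more than 2 percentage points) (dawn / autumn / noon / none)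
4. amount of target and idle complex together at 1.5 min, in percent of the starting material charged, after noon

- dawn: doubling the amount of catalyst, all else as stated
- autumn: doubling the transfer coefficient of step 3, all else as stated
- noon: doubling the saturation concentration of gas phase, all else as stated

- what is said of target includes idle complex
- at the start none of the gas is dissolved
- run time (flask): 1.5 min

1. Write k for the rate constant of the last step, c for the saturation concentration and κ for k times c times the catalyst charged, which is 1.17 /min; with the gas at saturation and every catalyst free, κ is the pseudo-first-order constant of the starting material. The gas transfer has a half-life of 0.117 s, far shorter than the 35.5 s of that consumption, so I expect the solution at 50 s to stand at 99.2 % of saturation or above, a figure reckoned with the opening demand, and I expect autumn to bring hardly any gain.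

2. Target and isomer relax with a half-life of 0.0954 min, short against 1.5 min, so I take them balanced, with K the binding constant and E the isomer constant. If u is the converted fraction, I take the free share of catalyst as f = 1/(1+βu), leaving the bound target out of this estimate, where the tie-up number β, the binding constant times the charged starting material divided by 1+E, is 8.68. This is product inhibition in one figure.

3. Then du/dt = κf(1−u) integrates to κt = (1+β)L − βu, with L = −ln(1−u). So u = 0.5 falls at 2.02 min, where u grows by 0.110 /min. Stepping back to 1.5 min gives u = 44.2 % and f = 20.7 %.

4. Counting the bound target whole and sharing the rest by E, I commit to y = 25.3 %.

5. Noon and dawn both double κ, so the same step from double the time gives u = 60.7 % and free share 16.0 %. That makes noon 34.1 %, and dawn, whose larger charge of catalyst binds more target at the same free share, 36.1 %, which is more, so I choose dawn.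

The forecast says 27 %, above my figure, with 99.8 %, dawn and 34.7 %, holding that “the solution stays essentially saturated”.

The simulation gives 25.8 %, 99.8 %, dawn and 34.0 %, with gains of 11 percentage points for dawn, 8.2 points for noon and 0.021 points for autumn.

In the flask at 1.50 min, the relaxation half-life of target and isomer, 0.0954 min, is far shorter than the 2.7 min half-life of the starting material by its own step at that time, and 25.8 % target, idle complex counted, stands beside 17.6 % isomer. With the flask's turnover of 43.5 %, β gives a free share of catalyst of 21.0 %, and the simulation reads 21.8 %. For the same flask read at 6.0 min, stepping from u = 0.7 gives u = 76.1 %, so 23.9 % of the starting material left and 13.1 % of the catalyst free; the simulation has 24 % and 13.8 %.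

(The constants are those of an exercise, and the outcome is calculated.)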